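**Plan**

1. Retrosynthesis cuts the enal C=C first (Wittig at the C5 formyl group), then both C–C bonds to C3 of the dihydrofuran (C3a–C3 and C3–C2), then the O1–CH2 benzyl ether bond.
2. Enabling feature (benzofuran numbering: ring A fused, ring B the pendant aryl): C3 with its CH2OH carbon is the only ring atom missing from an O-benzylated 5-iodovanillin. There the iodine sits on C3a, the phenol oxygen is O1, the benzylic CH2 of ring B is C2 and the formyl carbon hangs on C5, so C3 can arrive as a carbene.
3. Forward: the ring B benzyl bromide (from 3,4-dihydroxy-5-methoxybenzaldehyde) is joined to the acetal of 5-iodovanillin by ether formation. The dihydrofuran ring, the only ring made, then closes in one palladium-catalysed C–H activation/carbene (4+1) annulation with ethyl diazoacetate.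
4. Ester reduction, acid unveiling of the aldehyde and catechol, and a Wittig reaction complete the side chain.
5. Stereochemistry: C2 (R) comes from a chiral ligand on palladium that selects one enantiotopic benzylic hydrogen; C3 follows from C2 by equilibration of the C3 ester to trans; the E-alkene comes from the stabilised ylide.

Key step: step 6

Assumption: the sense of induction of the chiral ligand in the C–H cleavage cannot be predicted with confidence, so the route is written for the ligand enantiomer that delivers 2R.

**Route**

Step 1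
Reactants: 1 3,4-dihydroxy-5-methoxybenzaldehyde
Product: 2 3-methoxy-4,5-bis(methoxymethoxy)benzaldehyde
Conditions: MOMCl (2.5 equiv), i-Pr2NEt (3 equiv), CH2Cl2, 0 °C to rt
Reagents that add atoms: chloromethyl methyl ether, COCCl
Why: Williamson-type O-alkylation of both phenols with the reactive α-chloro ether masks the catechol as MOM ethers, which are stable to base, palladium catalysis and hydride and fall to one later acid treatment.

Step 2
Reactants: 2 3-methoxy-4,5-bis(methoxymethoxy)benzaldehyde
Product: 3 [3-methoxy-4,5-bis(methoxymethoxy)phenyl]methanol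
Conditions: NaBH4, MeOH, 0 °C
Reagents that add atoms: none
Why: Borohydride reduction of an aromatic aldehyde to the benzylic alcohol is chemoselective and leaves the MOM ethers untouched.

Step 3
Reactants: 3 [3-methoxy-4,5-bis(methoxymethoxy)phenyl]methanol
Product: 4 5-(bromomethyl)-1-methoxy-2,3-bis(methoxymethoxy)benzene
Conditions: CBr4, PPh3, CH2Cl2, 0 °C; used at once
Reagents that add atoms: carbon tetrabromide, BrC(Br)(Br)Br
Why: The Appel reaction converts the primary benzylic alcohol into the bromide under neutral conditions that spare the acid-labile MOM ethers.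

Step 4
Reactants: 5 5-iodovanillin (4-hydroxy-3-iodo-5-methoxybenzaldehyde)
Product: 6 4-(1,3-dioxolan-2-yl)-2-iodo-6-methoxyphenol
Conditions: ethylene glycol (5 equiv), p-TsOH·H2O (2 mol %), toluene, reflux, Dean–Stark; NaHCO3 quench
Reagents that add atoms: ethylene glycol, OCCO
Why: Acid-catalysed acetalisation with azeotropic removal of water, a reaction known for vanillin itself with its phenol free, masks the formyl group before any acid-labile MOM ether is in the molecule.

Step 5
Reactants: 6 4-(1,3-dioxolan-2-yl)-2-iodo-6-methoxyphenol; 4 5-(bromomethyl)-1-methoxy-2,3-bis(methoxymethoxy)benzene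
Product: 7 2-[3-iodo-5-methoxy-4-{[3-methoxy-4,5-bis(methoxymethoxy)phenyl]methoxy}phenyl]-1,3-dioxolane
Conditions: K2CO3, DMF, rt to 50 °C
Reagents that add atoms: none
Why: Williamson ether synthesis, in which the phenoxide of 6 displaces the benzylic bromide of 4 (SN2) in a basic medium that preserves the acetal and the MOM ethers.

Step 6
Reactants: 7 2-[3-iodo-5-methoxy-4-{[3-methoxy-4,5-bis(methoxymethoxy)phenyl]methoxy}phenyl]-1,3-dioxolane; 8 ethyl diazoacetate
Product: 10 ethyl (2R,3R)-5-(1,3-dioxolan-2-yl)-7-methoxy-2-[3-methoxy-4,5-bis(methoxymethoxy)phenyl]-2,3-dihydro-1-benzofuran-3-carboxylate (trans ester), via cis C3 epimer 9 (not isolated)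
Conditions: Pd(OAc)2 (5 mol %), TADDOL-derived N,N-dimethylphosphoramidite (aryl = 3,5-xylyl, 10 mol %, enantiomer giving 2R), CsOPiv (30 mol %), Cs2CO3 (1.5 equiv), 8 (3 equiv, syringe pump, 8 h), toluene, 90 °C; then DBU (0.3 equiv), rt
Reagents that add atoms: none
Why: Proposed new method: zerovalent palladium, formed from Pd(OAc)2 and the phosphoramidite, inserts into the C3a–I bond of 7, pivalate-assisted concerted metalation–deprotonation of one O–CH2 hydrogen gives the five-membered C,C-palladacycle (Pd, C3a, C7a, O1, C2), the carbene from 8 then binds and aryl migration to the carbene carbon makes C3a–C3 and a six-membered palladacycle, from which C(sp3)–C(sp3) reductive elimination with retention at C2 makes C3–C2; should the carbene insert before the C–H cleavage, the same six-membered palladacycle results. The closest known reaction types are the capture of C(sp3)–H-derived five-membered C,C-palladacycles of 2-iodoaryl ethers by one-atom partners, the migratory insertion of arylpalladium carbenes made from diazoesters, and ligand-controlled enantioselective methylene C(sp3)–H arylation. The dihydrofuran ring closes in a formal (4+1) mode, C3a, C7a, O1 and C2 of 7 plus C3 from 8, the last bond being formed by reductive elimination from the six-membered palladacycle. C2 is fixed by the chiral ligand when one of the two enantiotopic benzylic hydrogens is removed and is carried through with retention, whereas C3 is set thermodynamically: the cis epimer 9 equilibrates through its ester enolate in the carbonate medium, finished with DBU, to trans 10 with aryl and ester on opposite faces. The step needs chemoselectivity for the O–CH2 hydrogens over the ortho C–H bonds of ring B (whose arylation would close a six-membered biaryl ether) and over carbene dimerisation; the O–CH2 hydrogens are doubly activated (α-oxygen and benzylic), each ortho position of ring B is flanked by an alkoxy group that would end up in a crowded bay position, the 7-methoxy group turns the O–CH2 bond toward palladium, and slow addition keeps the diazoester scarce.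

Step 7
Reactants: 10 ethyl (2R,3R)-5-(1,3-dioxolan-2-yl)-7-methoxy-2-[3-methoxy-4,5-bis(methoxymethoxy)phenyl]-2,3-dihydro-1-benzofuran-3-carboxylate
Product: 11 [(2R,3S)-5-(1,3-dioxolan-2-yl)-7-methoxy-2-[3-methoxy-4,5-bis(methoxymethoxy)phenyl]-2,3-dihydro-1-benzofuran-3-yl]methanol
Conditions: LiAlH4, THF, 0 °C; Fieser work-up
Reagents that add atoms: none
Why: Hydride reduction of the ester to the primary alcohol leaves the acetal and MOM ethers intact and does not touch either stereocentre (the change of descriptor at C3 is only a change of CIP priorities).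

Step 8
Reactants: 11 [(2R,3S)-5-(1,3-dioxolan-2-yl)-7-methoxy-2-[3-methoxy-4,5-bis(methoxymethoxy)phenyl]-2,3-dihydro-1-benzofuran-3-yl]methanol
Product: 12 (2R,3S)-2-(3,4-dihydroxy-5-methoxyphenyl)-3-(hydroxymethyl)-7-methoxy-2,3-dihydro-1-benzofuran-5-carbaldehyde
Conditions: HCl (2 M) in MeOH–THF–H2O (4:2:1), 40 °C
Reagents that add atoms: water, O
Why: Acid-catalysed hydrolysis of the dioxolane and transacetalisation of both aryl MOM ethers to methanol occur in one operation, methanol carrying off the formaldehyde unit as dimethoxymethane; any reversible acid opening of the benzylic C2–O1 bond can only re-close to the more stable trans ring because C3 is fixed.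

Step 9
Reactants: 12 (2R,3S)-2-(3,4-dihydroxy-5-methoxyphenyl)-3-(hydroxymethyl)-7-methoxy-2,3-dihydro-1-benzofuran-5-carbaldehyde; 13 (triphenylphosphoranylidene)acetaldehyde
Product: 14 cassyformin, (2E)-3-[(2R,3S)-2-(3,4-dihydroxy-5-methoxyphenyl)-3-(hydroxymethyl)-7-methoxy-2,3-dihydro-1-benzofuran-5-yl]prop-2-enal
Conditions: 13 (1.2 equiv), THF–toluene (1:1), 70 °C, argon
Reagents that add atoms: none
Why: Wittig reaction of the aryl aldehyde with the stabilised formylmethylene ylide adds two carbons and should give the E-enal (E from the stabilised ylide); the neutral ylide tolerates the free phenols and the alcohol, and the aldehyde ring carries no free phenol that would deactivate it.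

**Compound list**

1 | 3,4-dihydroxy-5-methoxybenzaldehyde | COc1cc(C=O)cc(O)c1O | starting material
2 | 3-methoxy-4,5-bis(methoxymethoxy)benzaldehyde | COc1cc(C=O)cc(OCOC)c1OCOC | intermediate
3 | [3-methoxy-4,5-bis(methoxymethoxy)phenyl]methanol | COc1cc(CO)cc(OCOC)c1OCOC | intermediate
4 | 5-(bromomethyl)-1-methoxy-2,3-bis(methoxymethoxy)benzene | COc1cc(CBr)cc(OCOC)c1OCOC | intermediate
5 | 5-iodovanillin (4-hydroxy-3-iodo-5-methoxybenzaldehyde) | COc1cc(C=O)cc(I)c1O | starting material
6 | 4-(1,3-dioxolan-2-yl)-2-iodo-6-methoxyphenol | COc1cc(C2OCCO2)cc(I)c1O | intermediate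
7 | 2-[3-iodo-5-methoxy-4-{[3-methoxy-4,5-bis(methoxymethoxy)phenyl]methoxy}phenyl]-1,3-dioxolane | COc1cc(C2OCCO2)cc(I)c1OCc1cc(OC)c(OCOC)c(OCOC)c1 | intermediate
8 | ethyl diazoacetate | CCOC(=O)C=[N+]=[N-] | starting material
9 | ethyl (2R,3S)-5-(1,3-dioxolan-2-yl)-7-methoxy-2-[3-methoxy-4,5-bis(methoxymethoxy)phenyl]-2,3-dihydro-1-benzofuran-3-carboxylate (cis ester, not isolated) | COc1cc([C@@H]2Oc3c(OC)cc(C4OCCO4)cc3[C@@H]2C(=O)OCC)cc(OCOC)c1OCOC | intermediate
10 | ethyl (2R,3R)-5-(1,3-dioxolan-2-yl)-7-methoxy-2-[3-methoxy-4,5-bis(methoxymethoxy)phenyl]-2,3-dihydro-1-benzofuran-3-carboxylate (trans ester) | COc1cc([C@@H]2Oc3c(OC)cc(C4OCCO4)cc3[C@H]2C(=O)OCC)cc(OCOC)c1OCOC | intermediate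
11 | [(2R,3S)-5-(1,3-dioxolan-2-yl)-7-methoxy-2-[3-methoxy-4,5-bis(methoxymethoxy)phenyl]-2,3-dihydro-1-benzofuran-3-yl]methanol | COc1cc([C@@H]2Oc3c(OC)cc(C4OCCO4)cc3[C@H]2CO)cc(OCOC)c1OCOC | intermediate
12 | (2R,3S)-2-(3,4-dihydroxy-5-methoxyphenyl)-3-(hydroxymethyl)-7-methoxy-2,3-dihydro-1-benzofuran-5-carbaldehyde | COc1cc([C@@H]2Oc3c(OC)cc(C=O)cc3[C@H]2CO)cc(O)c1O | intermediate
13 | (triphenylphosphoranylidene)acetaldehyde | O=CC=P(c1ccccc1)(c1ccccc1)c1ccccc1 | starting material
14 | cassyformin, (2E)-3-[(2R,3S)-2-(3,4-dihydroxy-5-methoxyphenyl)-3-(hydroxymethyl)-7-methoxy-2,3-dihydro-1-benzofuran-5-yl]prop-2-enal | COc1cc([C@@H]2Oc3c(OC)cc(/C=C/C=O)cc3[C@H]2CO)cc(O)c1O | target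

**Step count**

Total steps: 9. Longest linear sequence: 8 steps (from 1 through steps 1, 2, 3, 5, 6, 7, 8, 9); the branch from 5 joins at step 5.

**Steps most likely to fail**

1. Step 6 (the proposed new method). After oxidative addition the arylpalladium species may arylate an ortho C–H of ring B instead of cleaving an O–CH2 hydrogen, the carbene may dimerise faster than it is captured, or the two enantiotopic benzylic hydrogens may be poorly discriminated. The fallback uses known chemistry, sets out from 7 and returns at 10. Palladium-catalysed coupling of 7 with the Reformatsky reagent BrZnCH2CO2Et (Pd2(dba)3, XPhos, THF, 60 °C) should give ethyl arylacetate F1. Regitz diazo transfer (4-acetamidobenzenesulfonyl azide, DBU, MeCN) should then give ethyl aryldiazoacetate F2. The chiral dirhodium tetracarboxylate Rh2(DOSP)4 (whichever antipode delivers 2R) in toluene at −50 °C should effect enantioselective intramolecular 1,5 C–H insertion of the rhodium carbene into the benzylic O–CH2 bond to give cis ester 9, which DBU epimerises at C3 to 10. In this sequence the cross-coupling makes C3a–C3 and the ring closure makes only C3–C2.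

2. Step 9. The enal formed may react a second time with the ylide (over-homologation to the dienal), and the free catechol may be oxidised during prolonged heating. The fallback sets out from 11 and returns at 14. Hydrolysis of the dioxolane alone (PPTS, acetone–H2O, rt) should give MOM-protected aldehyde F3. A Wittig reaction with the ylide from (1,3-dioxolan-2-ylmethyl)triphenylphosphonium bromide and t-BuOK (THF, 0 °C to rt) should give vinyl dioxolane F4 as an E/Z mixture; this two-carbon unit cannot add twice because the new aldehyde stays masked, and no free phenol is exposed. Aqueous HCl in THF should then hydrolyse the dioxolane, let the enal settle to the E isomer and remove both MOM ethers, giving 14 directly.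

3. Step 4. Acetal formation on the vinylogous acid (a para-hydroxybenzaldehyde) may stop short of completion, and the acetal may revert while the free phenol is isolated. The fallback reverses the order, sets out from 5 and 4 and returns at 7. Williamson alkylation of 5 with 4 (K2CO3, DMF, rt) should give aldehyde ether F5. Noyori acetalisation under aprotic conditions that spare the MOM ethers (1,2-bis(trimethylsilyloxy)ethane, TMSOTf 2 mol %, CH2Cl2, −78 °C) should then give 7.

Further compounds
F1 | step 6 | ethyl 2-[5-(1,3-dioxolan-2-yl)-3-methoxy-2-{[3-methoxy-4,5-bis(methoxymethoxy)phenyl]methoxy}phenyl]acetate | COc1cc(C2OCCO2)cc(CC(=O)OCC)c1OCc1cc(OC)c(OCOC)c(OCOC)c1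
F2 | step 6 | ethyl 2-diazo-2-[5-(1,3-dioxolan-2-yl)-3-methoxy-2-{[3-methoxy-4,5-bis(methoxymethoxy)phenyl]methoxy}phenyl]acetate | COc1cc(C2OCCO2)cc(C(=[N+]=[N-])C(=O)OCC)c1OCc1cc(OC)c(OCOC)c(OCOC)c1
F3 | step 9 | (2R,3S)-3-(hydroxymethyl)-7-methoxy-2-[3-methoxy-4,5-bis(methoxymethoxy)phenyl]-2,3-dihydro-1-benzofuran-5-carbaldehyde | COc1cc([C@@H]2Oc3c(OC)cc(C=O)cc3[C@H]2CO)cc(OCOC)c1OCOC
F4 | step 9 | [(2R,3S)-5-[2-(1,3-dioxolan-2-yl)ethenyl]-7-methoxy-2-[3-methoxy-4,5-bis(methoxymethoxy)phenyl]-2,3-dihydro-1-benzofuran-3-yl]methanol (E/Z mixture) | COc1cc([C@@H]2Oc3c(OC)cc(C=CC4OCCO4)cc3[C@H]2CO)cc(OCOC)c1OCOC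
F5 | step 4 | 3-iodo-5-methoxy-4-{[3-methoxy-4,5-bis(methoxymethoxy)phenyl]methoxy}benzaldehyde | COc1cc(C=O)cc(I)c1OCc1cc(OC)c(OCOC)c(OCOC)c1
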